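## Retrosynthetic overview

1. Last bond C11=C12 (Wittig): furanoid C15 aldehyde 10 plus a C25 polyenyl ylide. The C25 unit comes from (R)-α-ionone (C6′ from the chiral pool), a vinyl Grignard C2 unit and the C10 dialdehyde 14.
2. The bicyclic furanoid end is not closed directly as a five-membered ring. It comes from the (5R,6S)-5,6-epoxy dienoate 7 by a 1,3-shift of oxygen, which grows the three-membered ring O/C5/C6 into the five-membered ring O/C5/C6/C7/C8 and creates C8.
3. Enabling feature: the ring oxygen sits on the fully substituted C5 and is bonded to C8 across the C6=C7 double bond, so the 2,5-dihydrofuran is the allylic isomer of a 5,6-oxirane carrying a 7E double bond. C5 (no H) and C1 (quaternary) close the hydride-shift and elimination exits of the opened oxirane.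
4. Epoxide 7 comes from β-cyclocitral by reduction, Sharpless epoxidation (sets C5/C6), oxidation and Horner–Wadsworth–Emmons extension with a C5 phosphonate.
5. Ring order: both carbocycles are bought; oxirane (step 2), then dihydrofuran (step 5). Stereocentres: C5 by catalyst control, C8 by transfer from the C6–O bond, C6′ bought.

Key step: step 5

Assumption: (R)-(+)-α-ionone of high enantiomeric purity is treated as a purchasable material (natural-grade α-ionone is this enantiomer); carotenoid locants are used throughout (C1–C15 for the furanoid half, primed locants for the ε half).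

## Route

Step 1
Reactants: 1 β-cyclocitral (2,6,6-trimethylcyclohex-1-ene-1-carbaldehyde)
Product: 2 β-cyclogeraniol ((2,6,6-trimethylcyclohex-1-en-1-yl)methanol)
Conditions: NaBH4, MeOH, 0 °C
Reagents that add atoms: none
Why: Borohydride 1,2-reduction of the hindered, non-enolisable enal (carbonyl hydride reduction) should give the allylic alcohol cleanly, and no stereocentre is formed.

Step 2
Reactants: 2 β-cyclogeraniol
Product: 3 [(1R,6R)-2,2,6-trimethyl-7-oxabicyclo[4.1.0]heptan-1-yl]methanol
Conditions: Ti(OiPr)4 (10 mol %), D-(−)-diethyl tartrate (13 mol %), t-BuOOH (2 equiv), 4 Å MS, CH2Cl2, −20 °C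
Reagents that add atoms: tert-butyl hydroperoxide, CC(C)(C)OO
Why: Sharpless asymmetric epoxidation of a tetrasubstituted primary allylic alcohol: the titanium–D-(−)-tartrate catalyst should deliver the peroxide oxygen to the alkene face that gives (2R,3R)-epoxides in the geraniol series, which sets both oxirane centres (1R,6R; carotenoid C5 = R) under catalyst control.

Step 3
Reactants: 3 [(1R,6R)-2,2,6-trimethyl-7-oxabicyclo[4.1.0]heptan-1-yl]methanol
Product: 4 (1S,6R)-2,2,6-trimethyl-7-oxabicyclo[4.1.0]heptane-1-carbaldehyde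
Conditions: (n-Pr4N)[RuO4] (5 mol %), N-methylmorpholine N-oxide (1.5 equiv), 4 Å MS, CH2Cl2, rt
Reagents that add atoms: none
Why: Ley–Griffith oxidation under neutral conditions should give the aldehyde without opening the oxirane; the aldehyde has no α-hydrogen, so nothing can epimerise, and the descriptor at C1 changes from R to S only through the CIP rank of the formyl group.

Step 4
Reactants: 4 (1S,6R)-2,2,6-trimethyl-7-oxabicyclo[4.1.0]heptane-1-carbaldehyde; 5 triethyl (2E)-3-methyl-4-phosphonobut-2-enoate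
Product: 7 ethyl (2E,4E)-3-methyl-5-[(1S,6R)-2,2,6-trimethyl-7-oxabicyclo[4.1.0]heptan-1-yl]penta-2,4-dienoate, via lithium phosphonate carbanion 6 (not isolated)
Conditions: 5, LiN(SiMe3)2, THF, −78 °C; then 4, −78 → 0 °C; chromatography
Reagents that add atoms: none
Why: Horner–Wadsworth–Emmons olefination with the vinylogous C5 phosphonate should attach the dienoate arm to the non-enolisable aldehyde with E geometry at the new C7=C8 bond and mainly E at C9=C10 (a minor 2Z isomer is removed by chromatography), and no stereocentre is touched.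

Step 5
Reactants: 7 ethyl (2E,4E)-3-methyl-5-[(1S,6R)-2,2,6-trimethyl-7-oxabicyclo[4.1.0]heptan-1-yl]penta-2,4-dienoate
Product: 8 ethyl (2E)-3-[(2R,7aR)-4,4,7a-trimethyl-2,4,5,6,7,7a-hexahydro-1-benzofuran-2-yl]but-2-enoate
Conditions: Cu(CF3COCHCOCF3)2 (Cu(hfacac)2, 5 mol %), toluene, 120 °C, sealed tube, Ar; chromatography on Et3N-treated silica
Reagents that add atoms: none
Why: Monovalent copper formed in situ from Cu(hfacac)2 should open the allylic C6–O bond of the vinyl oxirane with allyl transposition (SN2′-type oxidative addition to an oxygen-bound allylcopper species of trivalent copper), and C8–O reductive elimination then releases the catalyst, so that the oxygen stays on C5, moves from C6 to C8 and C7=C8 becomes C6=C7: the three-membered ring O/C5/C6 grows by C7 and C8 into the five-membered ring. The closest known reaction type is the copper-catalysed ring expansion of vinyl oxiranes to 2,5-dihydrofurans, which is stereoselective for E-alkenyl oxiranes. The only ring closed is the dihydrofuran, by C8–O bond formation in a formally 5-endo mode on the terminus of the C6–C7–C8 allyl unit, which is feasible because it runs as a reductive elimination from a six-membered oxa-cupracycle (or, in the ionic limit, as collapse of an allyl cation) and not as a 5-endo-trig addition to an isolated alkene. The new stereocentre C8 is controlled by the C5 centre and the 7E geometry: the cyclohexane ring holds the C5 oxygen on the C4 side of the allyl plane, so it can only be handed to that face of C8 in the s-cis conformer about C6–C7, which places the E substituent C9 cis to C4 and trans to the C5 methyl group, that is 8R from the 5R oxirane, while C5 is untouched and the C6 centre is consumed. The step needs the 1,3-shift to win over an alkyl 1,2-shift (Meinwald ring contraction), over elimination and over E/Z scrambling of C7=C8; C5 has no hydrogen and C1 is quaternary, so hydride shift to a ketone and elimination to a dienol are impossible, and the electron-poor dienoate on C8 disfavours the long-lived free allyl cation needed for an alkyl shift or for rotation about C7–C8.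

Step 6
Reactants: 8 ethyl (2E)-3-[(2R,7aR)-4,4,7a-trimethyl-2,4,5,6,7,7a-hexahydro-1-benzofuran-2-yl]but-2-enoate
Product: 9 (2E)-3-[(2R,7aR)-4,4,7a-trimethyl-2,4,5,6,7,7a-hexahydro-1-benzofuran-2-yl]but-2-en-1-ol
Conditions: i-Bu2AlH (2.2 equiv), CH2Cl2, −78 °C; aqueous potassium sodium tartrate work-up
Reagents that add atoms: none
Why: Hydride 1,2-reduction of the conjugated ester at low temperature should give the allylic alcohol without ionising the bis-allylic C8–O bond and without deprotonating C8, so the C8 configuration is kept.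

Step 7
Reactants: 9 (2E)-3-[(2R,7aR)-4,4,7a-trimethyl-2,4,5,6,7,7a-hexahydro-1-benzofuran-2-yl]but-2-en-1-ol
Product: 10 (2E)-3-[(2R,7aR)-4,4,7a-trimethyl-2,4,5,6,7,7a-hexahydro-1-benzofuran-2-yl]but-2-enal
Conditions: MnO2 (activated, excess), CH2Cl2, rt, dark
Reagents that add atoms: none
Why: Allylic oxidation with MnO2 is neutral and chemoselective for the allylic alcohol, so the acid-labile C8–O bond and the C8 configuration should survive.

Step 8
Reactants: 11 (R)-α-ionone ((3E)-4-[(1R)-2,6,6-trimethylcyclohex-2-en-1-yl]but-3-en-2-one)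
Product: 12 (1E)-3-methyl-1-[(1R)-2,6,6-trimethylcyclohex-2-en-1-yl]penta-1,4-dien-3-ol (vinyl-α-ionol, both epimers at C3)
Conditions: CH2=CHMgBr, THF, −20 → 0 °C; aq. NH4Cl
Reagents that add atoms: vinylmagnesium bromide, C=C[Mg]Br
Why: Grignard 1,2-addition to the enone carbonyl should give the tertiary bis-allylic alcohol; the new carbinol centre is formed without control and is destroyed in step 9, and C6′ is remote from the reacting carbonyl and left untouched.

Step 9
Reactants: 12 (1E)-3-methyl-1-[(1R)-2,6,6-trimethylcyclohex-2-en-1-yl]penta-1,4-dien-3-ol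
Product: 13 [(2E,4E)-3-methyl-5-[(1R)-2,6,6-trimethylcyclohex-2-en-1-yl]penta-2,4-dienyl]triphenylphosphonium bromide
Conditions: PPh3·HBr, MeOH, rt; crystallisation
Reagents that add atoms: triphenylphosphine hydrobromide, [Br-].[PH+](c1ccccc1)(c1ccccc1)c1ccccc1
Why: Allylic substitution with transposition (SN1/SN2′): loss of water should give a pentadienyl cation that triphenylphosphine captures at the unhindered primary terminus to give the conjugated E,E-dienyl phosphonium salt, and the mild acid at room temperature should not move the ring double bond, so C6′ is kept.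

Step 10
Reactants: 13 [(2E,4E)-3-methyl-5-[(1R)-2,6,6-trimethylcyclohex-2-en-1-yl]penta-2,4-dienyl]triphenylphosphonium bromide; 14 (2E,4E,6E)-2,7-dimethylocta-2,4,6-trienedial
Product: 16 (2E,4E,6E,8E,10E,12E)-2,7,11-trimethyl-13-[(1R)-2,6,6-trimethylcyclohex-2-en-1-yl]trideca-2,4,6,8,10,12-hexaenal, via C15 ylide 15 (not isolated)
Conditions: 14 (3 equiv), NaOMe, CH2Cl2/MeOH, 0 °C → rt; crystallisation of the all-E isomer
Reagents that add atoms: none
Why: Wittig olefination of one formyl group of the symmetrical dialdehyde (used in excess to suppress double olefination) by the semi-stabilised ylide should give the C25 aldehyde, whose all-E isomer is expected to crystallise, and no stereocentre is involved.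

Step 11
Reactants: 16 (2E,4E,6E,8E,10E,12E)-2,7,11-trimethyl-13-[(1R)-2,6,6-trimethylcyclohex-2-en-1-yl]trideca-2,4,6,8,10,12-hexaenal
Product: 17 (2E,4E,6E,8E,10E,12E)-2,7,11-trimethyl-13-[(1R)-2,6,6-trimethylcyclohex-2-en-1-yl]trideca-2,4,6,8,10,12-hexaen-1-ol
Conditions: NaBH4, THF/MeOH, 0 °C, dark
Reagents that add atoms: none
Why: Borohydride 1,2-reduction of the polyenal should give the primary polyenyl alcohol, and no stereocentre is formed.

Step 12
Reactants: 17 (2E,4E,6E,8E,10E,12E)-2,7,11-trimethyl-13-[(1R)-2,6,6-trimethylcyclohex-2-en-1-yl]trideca-2,4,6,8,10,12-hexaen-1-ol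
Product: 18 [(2E,4E,6E,8E,10E,12E)-2,7,11-trimethyl-13-[(1R)-2,6,6-trimethylcyclohex-2-en-1-yl]trideca-2,4,6,8,10,12-hexaenyl]triphenylphosphonium bromide
Conditions: PPh3·HBr, CH2Cl2/MeOH, 0 °C → rt, dark
Reagents that add atoms: triphenylphosphine hydrobromide, [Br-].[PH+](c1ccccc1)(c1ccccc1)c1ccccc1
Why: Acid-mediated allylic substitution of the polyenyl alcohol by triphenylphosphine (SN1 through the delocalised polyenyl cation with capture at the primary terminus, as in the formation of retinyl-type Wittig salts) should give the C25 phosphonium salt with the conjugated all-E chain.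

Step 13
Reactants: 18 [(2E,4E,6E,8E,10E,12E)-2,7,11-trimethyl-13-[(1R)-2,6,6-trimethylcyclohex-2-en-1-yl]trideca-2,4,6,8,10,12-hexaenyl]triphenylphosphonium bromide; 10 (2E)-3-[(2R,7aR)-4,4,7a-trimethyl-2,4,5,6,7,7a-hexahydro-1-benzofuran-2-yl]but-2-enal
Product: 21 (5R,8R,6′R)-5,8-epoxy-5,8-dihydro-β,ε-carotene (target CNP0168410.1), via C25 ylide 19 (not isolated), via 11Z isomer 20 (not isolated)
Conditions: 18, NaOMe, CH2Cl2/MeOH, 0 °C; then 10, 0 °C → rt; then n-heptane, 85 °C, Ar, dark; crystallisation or neutral alumina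
Reagents that add atoms: none
Why: Wittig olefination should join C11 of the aldehyde to C12 of the weakly basic, highly delocalised polyenyl ylide, so that γ-deprotonation of the enal at C8 should not compete; the E/Z mixture formed at C11=C12 is driven to the all-E isomer by thermal equilibration, and C5, C8 and C6′ are not touched.

## Compound list

1 | β-cyclocitral (2,6,6-trimethylcyclohex-1-ene-1-carbaldehyde) | CC1=C(C=O)C(C)(C)CCC1 | starting material
2 | β-cyclogeraniol ((2,6,6-trimethylcyclohex-1-en-1-yl)methanol) | CC1=C(CO)C(C)(C)CCC1 | intermediate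
3 | [(1R,6R)-2,2,6-trimethyl-7-oxabicyclo[4.1.0]heptan-1-yl]methanol | OC[C@@]12O[C@]1(C)CCCC2(C)C | intermediate
4 | (1S,6R)-2,2,6-trimethyl-7-oxabicyclo[4.1.0]heptane-1-carbaldehyde | O=C[C@@]12O[C@]1(C)CCCC2(C)C | intermediate
5 | triethyl (2E)-3-methyl-4-phosphonobut-2-enoate (commercial E/Z mixture, drawn as E) | CCOC(=O)/C=C(\C)CP(=O)(OCC)OCC | starting material
6 | lithium salt of the phosphonate carbanion of 5 | [Li+].CCOC(=O)/C=C(\C)[CH-]P(=O)(OCC)OCC | intermediate (not isolated)
7 | ethyl (2E,4E)-3-methyl-5-[(1S,6R)-2,2,6-trimethyl-7-oxabicyclo[4.1.0]heptan-1-yl]penta-2,4-dienoate (carotenoid 5R,6S) | CCOC(=O)/C=C(\C)/C=C/[C@@]12O[C@]1(C)CCCC2(C)C | intermediate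
8 | ethyl (2E)-3-[(2R,7aR)-4,4,7a-trimethyl-2,4,5,6,7,7a-hexahydro-1-benzofuran-2-yl]but-2-enoate (carotenoid 5R,8R) | CCOC(=O)/C=C(\C)[C@H]1C=C2C(C)(C)CCC[C@@]2(C)O1 | intermediate
9 | (2E)-3-[(2R,7aR)-4,4,7a-trimethyl-2,4,5,6,7,7a-hexahydro-1-benzofuran-2-yl]but-2-en-1-ol | OC/C=C(\C)[C@H]1C=C2C(C)(C)CCC[C@@]2(C)O1 | intermediate
10 | (2E)-3-[(2R,7aR)-4,4,7a-trimethyl-2,4,5,6,7,7a-hexahydro-1-benzofuran-2-yl]but-2-enal | O=C/C=C(\C)[C@H]1C=C2C(C)(C)CCC[C@@]2(C)O1 | intermediate
11 | (R)-α-ionone ((3E)-4-[(1R)-2,6,6-trimethylcyclohex-2-en-1-yl]but-3-en-2-one) | CC1=CCCC(C)(C)[C@H]1/C=C/C(C)=O | starting material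
12 | (1E)-3-methyl-1-[(1R)-2,6,6-trimethylcyclohex-2-en-1-yl]penta-1,4-dien-3-ol (both C3 epimers) | CC1=CCCC(C)(C)[C@H]1/C=C/C(C)(O)C=C | intermediate
13 | [(2E,4E)-3-methyl-5-[(1R)-2,6,6-trimethylcyclohex-2-en-1-yl]penta-2,4-dienyl]triphenylphosphonium bromide | CC1=CCCC(C)(C)[C@H]1/C=C/C(C)=C/C[P+](c1ccccc1)(c1ccccc1)c1ccccc1.[Br-] | intermediate
14 | (2E,4E,6E)-2,7-dimethylocta-2,4,6-trienedial | O=C/C(C)=C/C=C/C=C(C)/C=O | starting material
15 | C15 ylide from 13 | CC1=CCCC(C)(C)[C@H]1/C=C/C(C)=C/C=P(c1ccccc1)(c1ccccc1)c1ccccc1 | intermediate (not isolated)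
16 | (2E,4E,6E,8E,10E,12E)-2,7,11-trimethyl-13-[(1R)-2,6,6-trimethylcyclohex-2-en-1-yl]trideca-2,4,6,8,10,12-hexaenal | CC1=CCCC(C)(C)[C@H]1/C=C/C(C)=C/C=C/C(C)=C/C=C/C=C(C)/C=O | intermediate
17 | (2E,4E,6E,8E,10E,12E)-2,7,11-trimethyl-13-[(1R)-2,6,6-trimethylcyclohex-2-en-1-yl]trideca-2,4,6,8,10,12-hexaen-1-ol | CC1=CCCC(C)(C)[C@H]1/C=C/C(C)=C/C=C/C(C)=C/C=C/C=C(C)/CO | intermediate
18 | [(2E,4E,6E,8E,10E,12E)-2,7,11-trimethyl-13-[(1R)-2,6,6-trimethylcyclohex-2-en-1-yl]trideca-2,4,6,8,10,12-hexaenyl]triphenylphosphonium bromide | CC1=CCCC(C)(C)[C@H]1/C=C/C(C)=C/C=C/C(C)=C/C=C/C=C(C)/C[P+](c1ccccc1)(c1ccccc1)c1ccccc1.[Br-] | intermediate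
19 | C25 ylide from 18 | CC1=CCCC(C)(C)[C@H]1/C=C/C(C)=C/C=C/C(C)=C/C=C/C=C(C)/C=P(c1ccccc1)(c1ccccc1)c1ccccc1 | intermediate (not isolated)
20 | (11Z)-isomer of 21 | CC1=CCCC(C)(C)[C@H]1/C=C/C(C)=C/C=C/C(C)=C/C=C/C=C(C)/C=C\C=C(/C)[C@H]1C=C2C(C)(C)CCC[C@@]2(C)O1 | intermediate (not isolated)
21 | (5R,8R,6′R)-5,8-epoxy-5,8-dihydro-β,ε-carotene | CC1=CCCC(C)(C)[C@H]1/C=C/C(C)=C/C=C/C(C)=C/C=C/C=C(C)/C=C/C=C(\C)[C@H]1C=C2C(C)(C)CCC[C@@]2(C)O1 | target

## Step count and risks

Total step count: 13. Longest linear sequence: 8 steps (steps 1–7 and 13, from β-cyclocitral); the ε branch (steps 8–12) joins at step 13.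

Steps most likely to fail:

**Step 5 (key step).** What may go wrong: ionisation of the C6–O bond may outrun the copper-templated oxygen transfer, so that the C5→C6 alkyl shift (Meinwald-type ring contraction) or rotation about C7–C8 (loss of the C8 configuration) competes; the fully substituted, electron-poor oxirane may also fail to turn over. The fallback keeps the ring expansion but moves it to the end and triggers it with acid, which is classical chemistry; it sets out from 7 and comes back at 21. Ester 7 is reduced with i-Bu2AlH (CH2Cl2, −78 °C) to (2E,4E)-3-methyl-5-[(1S,6R)-2,2,6-trimethyl-7-oxabicyclo[4.1.0]heptan-1-yl]penta-2,4-dien-1-ol F1. MnO2 then oxidises F1 to (2E,4E)-3-methyl-5-[(1S,6R)-2,2,6-trimethyl-7-oxabicyclo[4.1.0]heptan-1-yl]penta-2,4-dienal F2. Wittig olefination of F2 with ylide 19 (from 18 and NaOMe, as in step 13) should give (5R,6S,6′R)-5,6-epoxy-5,6-dihydro-β,ε-carotene F3, the all-E isomer being isolated by crystallisation. The acid-catalysed epoxide–furanoid rearrangement (trace HCl in CHCl3, rt, short contact) is then expected to give 21 together with its C8 epimer (5R,8S,6′R)-5,8-epoxy-5,8-dihydro-β,ε-carotene F4, from which 21 is separated by HPLC.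

**Step 13.** What may go wrong: deprotonation of enal 10 at C8 by the ylide (epimerisation of C8), slow addition, or poor E selectivity at C11=C12. The fallback reverses the polarity of the coupling; it sets out from 9 (with 16 as partner) and comes back at 21. Alcohol 9 is converted under Appel conditions (CBr4, PPh3, 2,6-lutidine, CH2Cl2, 0 °C) into (2R,7aR)-2-[(2E)-4-bromobut-2-en-2-yl]-4,4,7a-trimethyl-2,4,5,6,7,7a-hexahydro-1-benzofuran F5. PPh3 (toluene, rt) should convert F5 into [(2E)-3-[(2R,7aR)-4,4,7a-trimethyl-2,4,5,6,7,7a-hexahydro-1-benzofuran-2-yl]but-2-enyl]triphenylphosphonium bromide F6 without any acid. NaOMe gives the furanoid C15 ylide F7, which is condensed with the C25 aldehyde 16; the same thermal equilibration as in step 13 (through 20) leads to 21. In this variant C8–H is no longer γ to a carbonyl group.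

**Step 4.** What may go wrong: sluggish addition of the vinylogous phosphonate anion to the neopentyl, α-quaternary aldehyde, attack through the α-carbon of the anion, and low 2E/2Z selectivity. The fallback builds the chain in two smaller pieces (C3, then C2); it sets out from 4 and comes back at 7. Wittig reaction of 4 with 1-(triphenylphosphoranylidene)propan-2-one (toluene, 100 °C) should give (3E)-4-[(1S,6R)-2,2,6-trimethyl-7-oxabicyclo[4.1.0]heptan-1-yl]but-3-en-2-one F8. Horner–Wadsworth–Emmons reaction of F8 with triethyl phosphonoacetate (NaH, THF, 0 °C → rt) then gives 7 after chromatographic removal of the 2Z isomer.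

Further compounds
F1 | step 5 | (2E,4E)-3-methyl-5-[(1S,6R)-2,2,6-trimethyl-7-oxabicyclo[4.1.0]heptan-1-yl]penta-2,4-dien-1-ol | OC/C=C(\C)/C=C/[C@@]12O[C@]1(C)CCCC2(C)C
F2 | step 5 | (2E,4E)-3-methyl-5-[(1S,6R)-2,2,6-trimethyl-7-oxabicyclo[4.1.0]heptan-1-yl]penta-2,4-dienal | O=C/C=C(\C)/C=C/[C@@]12O[C@]1(C)CCCC2(C)C
F3 | step 5 | (5R,6S,6′R)-5,6-epoxy-5,6-dihydro-β,ε-carotene | CC1=CCCC(C)(C)[C@H]1/C=C/C(C)=C/C=C/C(C)=C/C=C/C=C(C)/C=C/C=C(\C)/C=C/[C@@]12O[C@]1(C)CCCC2(C)C
F4 | step 5 | (5R,8S,6′R)-5,8-epoxy-5,8-dihydro-β,ε-carotene | CC1=CCCC(C)(C)[C@H]1/C=C/C(C)=C/C=C/C(C)=C/C=C/C=C(C)/C=C/C=C(\C)[C@@H]1C=C2C(C)(C)CCC[C@@]2(C)O1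
F5 | step 13 | (2R,7aR)-2-[(2E)-4-bromobut-2-en-2-yl]-4,4,7a-trimethyl-2,4,5,6,7,7a-hexahydro-1-benzofuran | BrC/C=C(\C)[C@H]1C=C2C(C)(C)CCC[C@@]2(C)O1
F6 | step 13 | [(2E)-3-[(2R,7aR)-4,4,7a-trimethyl-2,4,5,6,7,7a-hexahydro-1-benzofuran-2-yl]but-2-enyl]triphenylphosphonium bromide | [Br-].c1ccccc1[P+](c1ccccc1)(c1ccccc1)C/C=C(\C)[C@H]1C=C2C(C)(C)CCC[C@@]2(C)O1
F7 | step 13 | furanoid C15 ylide from F6 | c1ccccc1P(c1ccccc1)(c1ccccc1)=C/C=C(\C)[C@H]1C=C2C(C)(C)CCC[C@@]2(C)O1
F8 | step 4 | (3E)-4-[(1S,6R)-2,2,6-trimethyl-7-oxabicyclo[4.1.0]heptan-1-yl]but-3-en-2-one | CC(=O)/C=C/[C@@]12O[C@]1(C)CCCC2(C)C
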